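**Retrosynthetic overview**

1. Locants used throughout: C1 = quaternary carbon carrying C12H2OAc; C2 = ring CH2; C3 = CH‑OAc; C4 = CH‑OH; C5 = CMe2; C6 = spiro quaternary carbon; C7 = cage CH2; C8, C9 = cyclopropane CH; C10 = cyclopropane C‑Me; C11 = cage CH‑OAc. Ring A = C1–C6.
2. Endgame: C11–OAc comes from Baeyer–Villiger oxidation of an endo acetyl group (retention). C3–OAc and C4–OH come from a Woodward cis‑hydroxylation of a C3=C4 alkene on the C12 face.
3. The cyclopropane bond C8–C10 is made last in the cage, by 1,3 C–H insertion of a C8 carbene (Bamford–Stevens) in a norbornanone.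
4. Enabling feature: without C8–C10 the cage is a bicyclo[2.2.1]heptane whose six‑membered ring C6–C7–C8–C9–C10–C11 is a Diels–Alder retron. The five‑membered ring C1/C6/C7/C8/C9 becomes a 2‑silyloxy‑cyclopentadiene (oxygen on C8, 1,4 to the oxygenated C11) and C10–C11 comes from (E)‑pent‑3‑en‑2‑one, so one cycloaddition forms C6–C11 and C9–C10.
5. Ring order: ring A (from 2,2‑dimethylcyclohexane‑1,3‑dione; C1 set by palladium‑catalysed asymmetric allylation) → cyclopentenone (aldol) → bicyclo[2.2.1] core (Diels–Alder) → cyclopropane (C–H insertion).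

Key step: step 9

Remark (assumption): in step 5 the (R)‑phosphinooxazoline ligand is chosen by analogy with 2‑alkyl‑2‑allylcyclohexanones, CH2OBn taking the place of the alkyl group; the antipodal ligand would give the enantiomeric series. "Upper face" means the face of ring A that carries C12.

**Route**

Step 1
Reactants: 1 2,2‑dimethylcyclohexane‑1,3‑dione
Product: 2 6,6‑dimethyl‑5‑oxocyclohex‑1‑en‑1‑yl trifluoromethanesulfonate
Conditions: LiN(SiMe3)2, THF, −78 °C; PhNTf2, −78 °C → rt
Reagents that add atoms: N‑phenylbis(trifluoromethanesulfonimide), O=S(=O)(N(c1ccccc1)S(=O)(=O)C(F)(F)F)C(F)(F)F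
Why: Enol triflate formation; C2 is quaternary, so the symmetrical dione has one kind of enolisable position and mono‑enolisation/O‑triflation should give a single product.

Step 2
Reactants: 2 6,6‑dimethyl‑5‑oxocyclohex‑1‑en‑1‑yl trifluoromethanesulfonate
Product: 3 2,2‑dimethylcyclohex‑3‑en‑1‑one
Conditions: Pd(OAc)2 (5 mol %), PPh3, HCO2H, n‑Bu3N, DMF, 60 °C
Reagents that add atoms: none
Why: Palladium‑catalysed formate reduction of a vinyl triflate replaces C–OTf by C–H; the gem‑dimethyl carbon keeps the new alkene (future C3=C4) out of conjugation with the ketone.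

Step 3
Reactants: 3 2,2‑dimethylcyclohex‑3‑en‑1‑one; 4 benzyl chloromethyl ether
Product: 5 rac‑6‑[(benzyloxy)methyl]‑2,2‑dimethylcyclohex‑3‑en‑1‑one
Conditions: LiN(i‑Pr)2, THF, −78 °C; then 4, −78 → −20 °C
Reagents that add atoms: none
Why: Kinetic lithium enolate alkylation; only one α‑carbon (future C1) carries hydrogens, and the α‑chloro ether alkylates it on carbon to bring in C12 as its benzyl ether (racemic; the centre is erased in step 4).

Step 4
Reactants: 5 rac‑6‑[(benzyloxy)methyl]‑2,2‑dimethylcyclohex‑3‑en‑1‑one; 6 allyl chloroformate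
Product: 7 allyl 2‑[(benzyloxy)methyl]‑6,6‑dimethylcyclohexa‑1,4‑dien‑1‑yl carbonate
Conditions: LiN(SiMe3)2, TMEDA, THF, −78 °C; then 6
Reagents that add atoms: none
Why: Regiospecific enolisation (the other α‑carbon is quaternary) and O‑acylation of the tetrasubstituted lithium enolate by the chloroformate give the allyl enol carbonate.

Step 5
Reactants: 7 allyl 2‑[(benzyloxy)methyl]‑6,6‑dimethylcyclohexa‑1,4‑dien‑1‑yl carbonate
Product: 8 (S)‑6‑allyl‑6‑[(benzyloxy)methyl]‑2,2‑dimethylcyclohex‑3‑en‑1‑one
Conditions: Pd2(dba)3 (2.5 mol %), (R)‑t‑BuPHOX (6.25 mol %), THF, 25 °C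
Reagents that add atoms: none
Why: Palladium‑catalysed decarboxylative asymmetric allylic alkylation (Tsuji allylation with a chiral phosphinooxazoline): ionisation and loss of CO2 give an allyl‑palladium enolate that recombines at C1 on the enolate face chosen by the ligand, which sets C1; the (S)‑ligand is known to give (S)‑2‑allyl‑2‑methylcyclohexanone, so the (R)‑ligand is used here, and 2,2,6‑trisubstituted and α‑(silyloxymethyl) cyclohexanones are precedented substrates.

Step 6
Reactants: 8 (S)‑6‑allyl‑6‑[(benzyloxy)methyl]‑2,2‑dimethylcyclohex‑3‑en‑1‑one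
Product: 9 (R)‑6‑[(benzyloxy)methyl]‑2,2‑dimethyl‑6‑(2‑oxopropyl)cyclohex‑3‑en‑1‑one
Conditions: PdCl2 (10 mol %), CuCl, O2 (1 atm), DMF/H2O 7:1, rt
Reagents that add atoms: water, O (carbonyl oxygen); dioxygen, O=O (terminal oxidant)
Why: Wacker–Tsuji oxidation; Markovnikov oxypalladation of the terminal alkene gives the methyl ketone, while the hindered cis‑disubstituted ring alkene should react much more slowly.

Step 7
Reactants: 9 (R)‑6‑[(benzyloxy)methyl]‑2,2‑dimethyl‑6‑(2‑oxopropyl)cyclohex‑3‑en‑1‑one
Product: 10 (S)‑7a‑[(benzyloxy)methyl]‑4,4‑dimethyl‑1,4,7,7a‑tetrahydro‑2H‑inden‑2‑one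
Conditions: KOH (powdered), xylenes, 110 °C, Dean–Stark
Reagents that add atoms: none
Why: Intramolecular aldol condensation; the methyl ketone enolate (C7) adds to the C6 carbonyl in a five‑membered closure and removal of water drives the hindered addition, which has close precedent for 2,2,6,6‑tetrasubstituted cyclohexanones; C1 is untouched.

Step 8
Reactants: 10 (S)‑7a‑[(benzyloxy)methyl]‑4,4‑dimethyl‑1,4,7,7a‑tetrahydro‑2H‑inden‑2‑one
Product: 11 tert‑butyl({(S)‑7a‑[(benzyloxy)methyl]‑4,4‑dimethyl‑7,7a‑dihydro‑4H‑inden‑2‑yl}oxy)dimethylsilane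
Conditions: TBSOTf, Et3N, CH2Cl2, 0 °C
Reagents that add atoms: tert‑butyldimethylsilyl trifluoromethanesulfonate, CC(C)(C)[Si](C)(C)OS(=O)(=O)C(F)(F)F
Why: Silyl dienol ether formation; C9 holds the only enolisable hydrogens (C1 and C5 are quaternary, so no γ‑deprotonation is possible), which gives the 2‑silyloxy‑cyclopentadiene, and this diene cannot isomerise by 1,5‑hydrogen shift because C1 is quaternary.

Step 9
Reactants: 11 tert‑butyl({(S)‑7a‑[(benzyloxy)methyl]‑4,4‑dimethyl‑7,7a‑dihydro‑4H‑inden‑2‑yl}oxy)dimethylsilane; 12 (E)‑pent‑3‑en‑2‑one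
Product: 13 Diels–Alder adduct: ring‑A‑fused 2‑(tert‑butyldimethylsilyloxy)bicyclo[2.2.1]hept‑2‑ene (bridgeheads C6 and C9; enol ether C7=C8; bridge carbon C1 with C12H2OBn syn to C7=C8; endo acetyl on C11; exo methyl on C10)
Conditions: 12 (3 equiv), toluene, 100 °C, sealed tube, BHT (cat.)
Reagents that add atoms: none
Why: A thermal endo‑selective [4+2] cycloaddition (Diels–Alder), with close precedent in the reactions of 2‑trialkylsilyloxy‑cyclopentadienes with enones; the siloxy group on C8 makes C9 the nucleophilic terminus, so C9 bonds to the β‑carbon C10 and the hindered terminus C6 to the acyl‑bearing C11, in an asynchronous transition state whose long forming bond is the congested C6–C11 bond. The cycloaddition closes the six‑membered ring C6–C7–C8–C9–C10–C11 suprafacially on both partners, and with it the second five‑membered ring C6–C11–C10–C9–C1 of the bicyclo[2.2.1]heptene. C6 and C9 are set by the diene face: the dienophile adds anti to C12 and to the pseudo‑axial C5 methyl, which lie on the same face because ring A is fused through C1–C6. C11 is set by the endo rule (acetyl under the diene, hydrogen towards the C1 bridge) and C10 by the E geometry of 12 (methyl exo, hydrogen endo, as the later C–H insertion requires). The step needs regio‑, endo‑ and facial selectivity, secured respectively by the siloxy and C6‑alkyl substituents, by secondary orbital overlap reinforced by the clash an exo acetyl would have with ring A, and by the quaternary centre C1. The silyl enol ether left in 13 keeps C8 differentiated from the new methyl ketone.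

Step 10
Reactants: 13 Diels–Alder adduct
Product: 15 keto alcohol: ring‑A‑fused bicyclo[2.2.1]heptan‑2‑one (C8=O; C7H2) with endo 1‑hydroxyethyl on C11 (carbinol epimers), exo methyl on C10 and C12H2OBn on C1, via silyl enol ether carbinol 14 (not isolated)
Conditions: NaBH4, MeOH/THF, 0 °C → rt; then 1 M HCl, THF, rt
Reagents that add atoms: none
Why: Borohydride reduction masks the methyl ketone as a carbinol (epimer mixture, re‑oxidised in step 15) while C8 is still protected as its silyl enol ether; acid hydrolysis then releases the C8 ketone alone, C7 being protonated to CH2.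

Step 11
Reactants: 15 keto alcohol
Product: 16 p‑toluenesulfonylhydrazone of 15 at C8
Conditions: TsNHNH2, MeOH, AcOH (cat.), 50 °C
Reagents that add atoms: p‑toluenesulfonohydrazide, Cc1ccc(cc1)S(=O)(=O)NN
Why: Tosylhydrazone formation by condensation at the only ketone.

Step 12
Reactants: 16 p‑toluenesulfonylhydrazone of 15
Product: 18 nortricyclene carbinol: ring‑A‑fused tricyclo[2.2.1.0(2,6)]heptane (cyclopropane C8–C9–C10; C10 methyl) with 1‑hydroxyethyl on C11 (on the C7 side), C12H2OBn on C1 and the C3=C4 alkene, via diazoalkane 17 (not isolated)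
Conditions: NaH (2.5 equiv), diglyme, rt → 150 °C
Reagents that add atoms: none
Why: Aprotic Bamford–Stevens reaction; the sodium salt loses sulfinate to give the diazoalkane and then the C8 carbene, which inserts with retention into the rigidly held endo C10–H (1,3 C–H insertion, as in the camphor‑to‑tricyclene conversion), forming C8–C10 and the cyclopropane; the cage fixes the new centre C8, and excess NaH keeps the hydroxyl as alkoxide so the diazoalkane is not protonated.

Step 13
Reactants: 18 nortricyclene carbinol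
Product: 19 diol: as 18 with C12H2OH in place of C12H2OBn
Conditions: Na, NH3 (l), THF, −78 °C; NH4Cl
Reagents that add atoms: none
Why: Dissolving‑metal cleavage of the benzyl ether, which should leave the isolated alkene, the unactivated cyclopropane and the alkoxide untouched.

Step 14
Reactants: 19 diol
Product: 20 primary acetate: as 19 with C12H2OAc, the side‑chain carbinol free
Conditions: Ac2O (1.1 equiv), pyridine, 0 °C
Reagents that add atoms: acetic anhydride, CC(=O)OC(C)=O
Why: Selective acetylation of the primary hydroxyl; the secondary carbinol sits next to C11, which is flanked by the quaternary C6 and the fully substituted C10, and should not react without an acyl‑transfer catalyst.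

Step 15
Reactants: 20 primary acetate
Product: 21 methyl ketone: nortricyclene with acetyl on C11 (on the C7 side), C12H2OAc on C1 and the C3=C4 alkene
Conditions: Dess–Martin periodinane, NaHCO3, CH2Cl2, rt
Reagents that add atoms: none
Why: Dess–Martin oxidation of the secondary carbinol regenerates the methyl ketone; C11 should not epimerise because the acetyl already occupies the less hindered position away from ring A.

Step 16
Reactants: 21 methyl ketone
Product: 23 hydroxy acetate: as 21 with C3–OAc and C4–OH in place of the alkene (both on the upper face, cis to C12), via trans‑iodo acetate 22 (not isolated)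
Conditions: I2 (1.05 equiv), AgOAc (2.2 equiv), AcOH, rt; then H2O, AcOH, 60 °C
Reagents that add atoms: silver acetate, CC(=O)[O-].[Ag+]; water, O
Why: Woodward cis‑hydroxylation; the iodonium ion forms on the face opposite C12 and the axial C5 methyl, acetate opens it trans‑diaxially at C3 from above (22), the acetate carbonyl then displaces the anti‑periplanar iodide with silver assistance, and hydrolysis of the dioxolanylium ion leaves both oxygens cis on the C12 face with the hemi‑orthoester collapsing to the axial C3 acetate and equatorial C4 hydroxyl, as in the classical conversion of steroidal 2‑enes into 2β,3β‑diols; C12 is acetylated beforehand so that its oxygen cannot capture the iodonium ion as an ether.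

Step 17
Reactants: 23 hydroxy acetate
Product: 24 target CNP0197219.1
Conditions: mCPBA, NaHCO3, CH2Cl2, rt
Reagents that add atoms: 3‑chloroperoxybenzoic acid, OOC(=O)c1cccc(Cl)c1
Why: Baeyer–Villiger oxidation; the secondary C11 migrates in preference to methyl with retention of configuration, turning the acetyl group into the C11 acetate of the target.

**Compound list**

1 | 2,2‑dimethylcyclohexane‑1,3‑dione | CC1(C)C(=O)CCCC1=O | starting material
2 | 6,6‑dimethyl‑5‑oxocyclohex‑1‑en‑1‑yl trifluoromethanesulfonate | CC1(C)C(=O)CCC=C1OS(=O)(=O)C(F)(F)F | intermediate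
3 | 2,2‑dimethylcyclohex‑3‑en‑1‑one | CC1(C)C=CCCC1=O | intermediate
4 | benzyl chloromethyl ether | ClCOCc1ccccc1 | starting material
5 | rac‑6‑[(benzyloxy)methyl]‑2,2‑dimethylcyclohex‑3‑en‑1‑one | O(Cc1ccccc1)CC1CC=CC(C)(C)C1=O | intermediate
6 | allyl chloroformate | C=CCOC(Cl)=O | starting material
7 | allyl 2‑[(benzyloxy)methyl]‑6,6‑dimethylcyclohexa‑1,4‑dien‑1‑yl carbonate | O(Cc1ccccc1)CC1=C(OC(=O)OCC=C)C(C)(C)C=CC1 | intermediate
8 | (S)‑6‑allyl‑6‑[(benzyloxy)methyl]‑2,2‑dimethylcyclohex‑3‑en‑1‑one | O(Cc1ccccc1)C[C@]1(CC=C)CC=CC(C)(C)C1=O | intermediate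
9 | (R)‑6‑[(benzyloxy)methyl]‑2,2‑dimethyl‑6‑(2‑oxopropyl)cyclohex‑3‑en‑1‑one | O(Cc1ccccc1)C[C@]1(CC(C)=O)CC=CC(C)(C)C1=O | intermediate
10 | (S)‑7a‑[(benzyloxy)methyl]‑4,4‑dimethyl‑1,4,7,7a‑tetrahydro‑2H‑inden‑2‑one | O(Cc1ccccc1)C[C@]12CC=CC(C)(C)C1=CC(=O)C2 | intermediate
11 | tert‑butyl({(S)‑7a‑[(benzyloxy)methyl]‑4,4‑dimethyl‑7,7a‑dihydro‑4H‑inden‑2‑yl}oxy)dimethylsilane | O(Cc1ccccc1)C[C@]12CC=CC(C)(C)C1=CC(O[Si](C)(C)C(C)(C)C)=C2 | intermediate
12 | (E)‑pent‑3‑en‑2‑one | C/C=C/C(C)=O | starting material
13 | Diels–Alder adduct (silyl enol ether C7=C8, endo acetyl on C11, exo methyl on C10, C12H2OBn syn to C7=C8) | O(Cc1ccccc1)C[C@]12CC=CC(C)(C)[C@]13C=C(O[Si](C)(C)C(C)(C)C)[C@H]2[C@H](C)[C@H]3C(C)=O | intermediate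
14 | silyl enol ether carbinol (13 with 1‑hydroxyethyl on C11, epimers) | O(Cc1ccccc1)C[C@]12CC=CC(C)(C)[C@]13C=C(O[Si](C)(C)C(C)(C)C)[C@H]2[C@H](C)[C@H]3C(C)O | intermediate
15 | keto alcohol (C8 ketone, endo 1‑hydroxyethyl on C11) | O(Cc1ccccc1)C[C@]12CC=CC(C)(C)[C@]13CC(=O)[C@H]2[C@H](C)[C@H]3C(C)O | intermediate
16 | p‑toluenesulfonylhydrazone of 15 | O(Cc1ccccc1)C[C@]12CC=CC(C)(C)[C@]13CC(=NNS(=O)(=O)c4ccc(C)cc4)[C@H]2[C@H](C)[C@H]3C(C)O | intermediate
17 | diazoalkane (C8 diazo) | O(Cc1ccccc1)C[C@]12CC=CC(C)(C)[C@]13CC(=[N+]=[N-])[C@H]2[C@H](C)[C@H]3C(C)O | intermediate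
18 | nortricyclene carbinol, benzyl ether | O(Cc1ccccc1)C[C@]12CC=CC(C)(C)[C@]13C[C@@H]1[C@H]2[C@]1(C)[C@H]3C(C)O | intermediate
19 | nortricyclene diol | OC[C@]12CC=CC(C)(C)[C@]13C[C@@H]1[C@H]2[C@]1(C)[C@H]3C(C)O | intermediate
20 | nortricyclene primary acetate | CC(=O)OC[C@]12CC=CC(C)(C)[C@]13C[C@@H]1[C@H]2[C@]1(C)[C@H]3C(C)O | intermediate
21 | nortricyclene methyl ketone (C11 acetyl, C12H2OAc, C3=C4) | CC(=O)OC[C@]12CC=CC(C)(C)[C@]13C[C@@H]1[C@H]2[C@]1(C)[C@H]3C(C)=O | intermediate
22 | trans‑iodo acetate (C3–OAc upper face, C4–I lower face) | CC(=O)OC[C@]12C[C@H](OC(C)=O)[C@@H](I)C(C)(C)[C@]13C[C@@H]1[C@H]2[C@]1(C)[C@H]3C(C)=O | intermediate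
23 | hydroxy acetate methyl ketone (C3–OAc, C4–OH, C11 acetyl) | CC(=O)OC[C@]12C[C@H](OC(C)=O)[C@H](O)C(C)(C)[C@]13C[C@@H]1[C@H]2[C@]1(C)[C@H]3C(C)=O | intermediate
24 | CNP0197219.1 | CC(=O)OC[C@]12C[C@H](OC(C)=O)[C@H](O)C(C)(C)[C@]13C[C@@H]1[C@H]2[C@]1(C)[C@H]3OC(C)=O | target

**Step count and risks**

Total steps: 17. Longest linear sequence: 17 steps (from 1).

Steps most likely to fail:

- **Step 9.** Bond formation at the congested terminus C6 may be too slow, and the higher temperatures then needed could erode facial and endo selectivity. The fallback sets out from 10 and returns at 18. Deprotonation of 10 with LiN(SiMe3)2 and addition of methyl (E)‑but‑2‑enoate should give, by two successive Michael additions (C9 onto the β‑carbon, then the ester enolate onto C6), keto ester F1. Only its ketone condenses with p‑toluenesulfonohydrazide, giving hydrazone F2, which under the conditions of step 12 passes through diazoalkane F3 to nortricyclene ester F4. LiAlH4 reduction gives primary alcohol F5, Dess–Martin oxidation aldehyde F6, and MeMgBr the carbinol 18.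

- **Step 16.** The iodonium ion may form or open on the wrong face, the acetate may migrate between O3 and O4, or acid may attack the cyclopropane. The fallback sets out from 21 and returns at 23. Epoxidation with dimethyldioxirane on the face opposite C12 gives epoxide F7. Trans‑diaxial acetolysis (AcOH, NaOAc) puts the acetate on C3 from above and leaves the C4 hydroxyl below, giving trans hydroxy acetate F8. Triflation (Tf2O, pyridine) gives triflate F9, and solvolysis in aqueous THF with 2,6‑lutidine lets the C3 acetate displace the anti‑periplanar triflate, so that the same dioxolanylium ion hydrolyses to 23.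

- **Step 12.** The carbene may be diverted into a 1,2‑hydrogen shift, or the diazoalkane may be protonated and enter cationic Wagner–Meerwein rearrangement under the hot basic conditions. The fallback sets out from 15 and returns at 18. Condensation with hydrazine hydrate gives the N‑unsubstituted hydrazone F10, which is oxidised with activated MnO2 at room temperature to diazoalkane 17; this is decomposed by irradiation in pentane at low temperature, without strong base, to give 18.

Further compounds
F1 | step 9 | keto ester (C8 ketone, endo CO2Me on C11, exo methyl on C10) | O(Cc1ccccc1)C[C@]12CC=CC(C)(C)[C@]13CC(=O)[C@H]2[C@H](C)[C@H]3C(=O)OC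
F2 | step 9 | p‑toluenesulfonylhydrazone of F1 | O(Cc1ccccc1)C[C@]12CC=CC(C)(C)[C@]13CC(=NNS(=O)(=O)c4ccc(C)cc4)[C@H]2[C@H](C)[C@H]3C(=O)OC
F3 | step 9 | diazoalkane ester | O(Cc1ccccc1)C[C@]12CC=CC(C)(C)[C@]13CC(=[N+]=[N-])[C@H]2[C@H](C)[C@H]3C(=O)OC
F4 | step 9 | nortricyclene methyl ester | O(Cc1ccccc1)C[C@]12CC=CC(C)(C)[C@]13C[C@@H]1[C@H]2[C@]1(C)[C@H]3C(=O)OC
F5 | step 9 | nortricyclene primary alcohol | O(Cc1ccccc1)C[C@]12CC=CC(C)(C)[C@]13C[C@@H]1[C@H]2[C@]1(C)[C@H]3CO
F6 | step 9 | nortricyclene aldehyde | O(Cc1ccccc1)C[C@]12CC=CC(C)(C)[C@]13C[C@@H]1[C@H]2[C@]1(C)[C@H]3C=O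
F7 | step 16 | C3–C4 epoxide on the face opposite C12 | CC(=O)OC[C@]12C[C@H]4O[C@H]4C(C)(C)[C@]13C[C@@H]1[C@H]2[C@]1(C)[C@H]3C(C)=O
F8 | step 16 | trans hydroxy acetate (C3–OAc upper face, C4–OH lower face) | CC(=O)OC[C@]12C[C@H](OC(C)=O)[C@@H](O)C(C)(C)[C@]13C[C@@H]1[C@H]2[C@]1(C)[C@H]3C(C)=O
F9 | step 16 | C4 triflate of F8 | CC(=O)OC[C@]12C[C@H](OC(C)=O)[C@@H](OS(=O)(=O)C(F)(F)F)C(C)(C)[C@]13C[C@@H]1[C@H]2[C@]1(C)[C@H]3C(C)=O
F10 | step 12 | N‑unsubstituted hydrazone of 15 | O(Cc1ccccc1)C[C@]12CC=CC(C)(C)[C@]13CC(=NN)[C@H]2[C@H](C)[C@H]3C(C)O
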